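I had no rate constant for this flask, just a plateau in its readings, so I worked with the fraction left and not the fraction made.

- theta: left-handed substrate 5 mM; right-handed substrate 5 mM; partner 20 mM; the very flask that is asked about, followed so far
- flask: left-handed substrate 5.0 mM; partner 20.0 mM; right-handed substrate 5.0 mM; time 20 min

theta run (percent of the left-handed substrate and right-handed substrate together charged)

| time / min | left-handed product / % | left-handed substrate / % |
|---|---|---|
| 2.00 | 44.6 | 18.3 |
| 4.00 | 48.6 | 15.7 |
| 6.00 | 48.7 | 15.6 |
| 8.00 | 49.1 | 15.3 |
| 10.0 | 49.5 | 16.2 |
| 12.0 | 49.0 | 15.6 |

(scatter of a reading: 0.3 percentage points)

- north: at 20 min add left-handed substrate, 50.0 % of the amount charged, then wait 10 min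
- west: at 20 min take out 90 % of the left-handed product then present, then wait 10 min
- north-east: change nothing and wait 10 min more
- north-west: at 20 min add partner, 100 % of the amount charged, then wait 10 min

- partner is single-handed; left-handed substrate and right-handed substrate are mirror images of each other, charged as a racemate, each of them at the stated concentration
- what is taken out of left-handed product is counted as made
- additions bring no volume worth counting
- the handed part of partner does not stay in what it makes, so the products of the two hands are mirror images too

1. left-handed product, in percent of the left-handed substrate and right-handed substrate together first charged, at 20 min
2. the option that brings most further left-handed product ("none" if no option brings more than 2 percentage points) (north / west / north-east / north-west / none)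
3. left-handed product present, with what was taken out counted in, in percent of the left-handed substrate and right-handed substrate together first charged, after west
4. left-handed product present, with what was taken out counted in, in percent of the left-handed substrate and right-handed substrate together first charged, after north-east

The decision was which option the next run should take. From 4.00 min on in the theta run, left-handed substrate read about 15.7 % and left-handed product about 49.0 %, so the readings had levelled off with substrate still there, and I suspected the partner. Those two readings sum to 64.7 %, more than the left-handed half of the charge, so the substrate hands interconvert. I therefore took right-handed substrate as equal to left-handed, which left a fraction 31.4 % of all substrate.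

I assumed a pseudo-first-order loss of substrate in [partner], with partner lost on its own clock, so that logarithms of the fraction left add up. I called 0.0580 mM⁻¹ the dose per partner: minus the natural logarithm of the fraction of substrate left, divided by the [partner] charged.

Waiting, adding substrate and taking out product add no partner, so I reckoned no dose and a left-handed product still near 49.0 %. A fresh charge of partner (100 %) should take substrate from 31.4 % to 9.86 %. At the left-handed share of what had reacted, 71.4 %, I expected a gain of 15 percentage points, more than the margin of 2 points.

The forecast gave 49 % now, 49 % after west and 49 % after north-east, and it chose north-west: “Fresh partner should therefore restart the reaction.”

The flask gave 49.2 % now, 49.2 % after west and 49.2 % after north-east, and the best option was north-west, with a gain of 18 points against 0 points for north, 0 points for west and 0 points for north-east.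

    partner → decomposed reagent (k = 0.0200 s⁻¹)
    partner + left-handed substrate → left-handed product (k = 2.80 M⁻¹ s⁻¹)
    right-handed substrate ⇌ achiral form (K = 0.0370, k = 0.0410 s⁻¹)
    left-handed substrate ⇌ achiral form (K = 0.0370, k = 0.0410 s⁻¹)
    partner + right-handed substrate → right-handed product (k = 0.880 M⁻¹ s⁻¹)
    partner ⇌ dormant form (K = 0.580, k = 0.0240 s⁻¹)

At 20.0 min in the flask, partner, the limiting reagent, stood at 0 % of its charge, and left-handed and right-handed substrate stood at 15.8 % and 15.8 %. The gain of 18 points on north-west was more than my reckoned 15 points. In the neighbouring flask, charged with 5.0 mM of partner and otherwise the same, the dose per partner gives 74.8 % of each substrate left and 18.0 % of left-handed product. That flask kept 77 % of its left-handed substrate and 77 % of its right-handed substrate, and it held 16.6 % of left-handed product.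

The runs are calculated for an exercise, noise included.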